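Watch the free nucleophile.

    electrophile + target ⇌ idle adduct, settled at all times (K1 = 96.7 L mol⁻¹)
    electrophile + nucleophile → acid set free + target (k2 = 0.00162 L mol⁻¹ s⁻¹)
    nucleophile + acid set free ⇌ protonated nucleophile, settled at all times (K3 = 33000 L mol⁻¹)

electrophile 0.031 M; time 15 h

- the concentration of nucleophile at which the part of the electrophile that has reacted at 15 h is just 70%, in M

- percent here means electrophile units held: one idle adduct counts as two
- what is said of target includes idle adduct
- the amount of nucleophile is what is sought; it is there from the start
- what has gone from electrophile into another species counts as reacted, even if it can come back
- in an amount of target, one idle adduct counts as one target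
- run time (flask): 15 h

At the meeting I argued first that the wanted point leaves 0.00930 M of electrophile free, and that the adduct balance at that level makes the reacted electrophile correspond to 0.0147 M of target, idle adduct included, which at two nucleophiles per target, one reacting and one taking up the acid, comes to 0.0295 M, an amount I named the nucleophile bill, two nucleophiles for every target formed. I then proposed to reckon only the remainder above the bill: with the acid bound, free nucleophile decays in a pseudo-first-order way at 2 k2 c(electrophile), so holding c(electrophile) at its end value leaves a free share of 19.6% and asks for a charge of 0.0367 M, a remainder of 0.00720 M. I added that this charge overstates the need, since c(electrophile) starts higher, so I committed to the midpoint, 0.0331 M, and that K3 times the remainder, which is the ratio of protonated nucleophile to acid set free with that much nucleophile free, is 238, so counting the acid as bound stands in my reckoning. The forecast, holding that “each acid released removes about one nucleophile”, put the need at 0.0201 M, within 0.019 M to 0.0215 M, and I minuted that even its high end stands below my bill.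

The simulation gives 0.0323 M. In this flask at 15.0 h, 9.34% of the charged nucleophile is still free, while the bill comes to 91.3% of the charge. In a second flask, charged with 0.0258 M of nucleophile, 60.7% of the electrophile has reacted at 15 h, and the bill for that level is 0.0244 M.

The numbers of this flask are made up.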